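The retrosynthesis first raises C7 from CH2OH to CHO, then cuts the C2–Br and C6–Br bonds together. The C3–Br bond is never cut and is bought in place.
This works because, in the one benzene ring, the C1 hydroxyl is flanked by C2–Br and C6–Br and its para carbon C4 is blocked by C7. Only C3–Br lies meta to oxygen, so the phenol can place the other two bromines itself.
Forward: 2-bromo-4-hydroxybenzaldehyde 1 takes up two bromine atoms from bromine 2, passing through monobromination product 3, to give tribromoaldehyde 4. Hydride reduction of 4 then gives target 5. No ring is formed, since the arene is purchased.
C7 stays at the aldehyde level during halogenation because a para-hydroxybenzyl alcohol would invite ipso attack at C4 with loss of the one-carbon unit.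
Stereochemistry: the target is achiral, with no stereocentre and no double-bond geometry to control.

Key step: step 1

Remark on locants: C1–C7 above are those of the target phenol (OH on C1, C7 on C4). In the steps the aldehydes carry their own numbering (CHO on C1, OH on C4). Target C2, C6 and C3 therefore correspond to aldehyde C3, C5 and C2.
Assumption: 1 is taken as a catalogue compound and used as purchased.

Step 1
Reactants: 1 2-bromo-4-hydroxybenzaldehyde; 2 bromine
Product: 4 2,3,5-tribromo-4-hydroxybenzaldehyde, via 2,5-dibromo-4-hydroxybenzaldehyde 3 (not isolated)
Conditions: Br2 (2.1 equiv), NaOAc (2.5 equiv), glacial AcOH, 15 °C → rt, then 45 °C; H2O, filtration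
Reagents that add atoms: bromine 2, BrBr
Why: This is a twofold electrophilic aromatic bromination of a phenol: the C4 hydroxyl feeds electron density to C3 and C5, each of which attacks Br2 to give an arenium ion that rearomatises by losing its proton to acetate. The open C5 site (para to the C2 bromine) should react first to give 3, and the hydroxyl keeps 3 nucleophilic enough for the slower attack at C3, which is wedged between the hydroxyl and the C2 bromine, hence the gentle warming at the end. The closest known reaction is the conversion of 4-hydroxybenzaldehyde into its 3,5-dibromo derivative with Br2 in AcOH/NaOAc, and the exhaustive bromination of 3-bromophenol shows that a carbon flanked by OH and Br is still substituted. Selectivity is needed against C6 and against ipso attack at C1: C6 is meta to the hydroxyl and ortho to the formyl group and so is doubly disfavoured, whereas C3 and C5 are ortho to OH, meta to CHO and ortho/para to the C2 bromine, so all three directors agree. Ipso attack at C1 with loss of the formyl carbon is held back by the near-stoichiometric bromine charge, by water-poor acetic acid that offers no hydrate route for expelling that carbon, by NaOAc removing HBr, and by the C2 bromine shielding C1. No ring closes and no stereocentre is formed.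

Step 2
Reactants: 4 2,3,5-tribromo-4-hydroxybenzaldehyde
Product: 5 2,3,6-tribromo-4-(hydroxymethyl)phenol
Conditions: NaBH4 (1.5 equiv), THF–H2O (4:1), 0 °C → rt; then 1 M HCl to pH 4–5, 0 °C
Reagents that add atoms: none
Why: In this borohydride reduction of an aromatic aldehyde, hydride adds chemoselectively to the formyl carbon while the aryl bromides stay inert to NaBH4, the acidic phenol consumes part of the hydride (hence the excess), and the alcohol-free medium with cold, mild acidification should keep the para-hydroxybenzyl alcohol from ionising to a quinone methide; no stereocentre arises.

Compound list
1 | 2-bromo-4-hydroxybenzaldehyde | O=Cc1ccc(O)cc1Br | starting material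
2 | bromine | BrBr | starting material
3 | 2,5-dibromo-4-hydroxybenzaldehyde | O=Cc1cc(Br)c(O)cc1Br | intermediate
4 | 2,3,5-tribromo-4-hydroxybenzaldehyde | O=Cc1cc(Br)c(O)c(Br)c1Br | intermediate
5 | 2,3,6-tribromo-4-(hydroxymethyl)phenol | OCc1cc(Br)c(O)c(Br)c1Br | target

Total step count: 2
Longest linear sequence: 2

Steps most likely to fail (the route has only two steps, so both are ranked, the riskier first)

Step 1. The second bromination at the crowded C3 position may stall at the dibromo stage. Forcing it with more bromine or heat may open ipso attack at C1, with loss of the formyl carbon. The fallback replaces the formyl group with a cyano group, which cannot leave as an electrofuge, so excess bromine and heat become tolerable. It sets out from 1. NH2OH·HCl and HCO2Na in refluxing HCO2H should convert 1 through (E)-2-bromo-4-hydroxybenzaldehyde oxime F1 into 2-bromo-4-hydroxybenzonitrile F2 in one pot. Excess Br2 with NaOAc in AcOH at 60 °C, the same reaction type as the well-known dibromination of 4-hydroxybenzonitrile, should then lead through 2,5-dibromo-4-hydroxybenzonitrile F3 to 2,3,5-tribromo-4-hydroxybenzonitrile F4. Partial reduction with iBu2AlH (3 equiv, toluene–CH2Cl2, −78 → 0 °C) followed by aqueous HCl should release the aldehyde, and the route is rejoined at 4.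

Step 2. Hydride addition may be slow because the carbonyl is conjugated with the phenolate formed in the basic medium. On acidification the benzylic oxygen may also be lost by ionisation towards a quinone methide, followed by ether formation or oligomerisation. The fallback masks the phenol so that neither process can operate. It sets out from 4. TBSCl and imidazole in DMF at rt should give 2,3,5-tribromo-4-[(tert-butyldimethylsilyl)oxy]benzaldehyde F5. NaBH4 in THF–EtOH at 0 °C should reduce this to {2,3,5-tribromo-4-[(tert-butyldimethylsilyl)oxy]phenyl}methanol F6. Bu4NF buffered with AcOH in THF at 0 °C should then remove the silyl group under nearly neutral conditions, and the route is rejoined at 5.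

Further compounds
F1 | step 1 | (E)-2-bromo-4-hydroxybenzaldehyde oxime | O/N=C/c1ccc(O)cc1Br
F2 | step 1 | 2-bromo-4-hydroxybenzonitrile | N#Cc1ccc(O)cc1Br
F3 | step 1 | 2,5-dibromo-4-hydroxybenzonitrile | N#Cc1cc(Br)c(O)cc1Br
F4 | step 1 | 2,3,5-tribromo-4-hydroxybenzonitrile | N#Cc1cc(Br)c(O)c(Br)c1Br
F5 | step 2 | 2,3,5-tribromo-4-[(tert-butyldimethylsilyl)oxy]benzaldehyde | O=Cc1cc(Br)c(O[Si](C)(C)C(C)(C)C)c(Br)c1Br
F6 | step 2 | {2,3,5-tribromo-4-[(tert-butyldimethylsilyl)oxy]phenyl}methanol | OCc1cc(Br)c(O[Si](C)(C)C(C)(C)C)c(Br)c1Br
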